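**Retrosynthetic overview**
- Forward map: acid chloride 1 + alkyne 2 → ynone 3 → allenyl ketone 4 (in the flask) → furan 5 (target).
- Disconnection A (last step, C–O): open the furan O1–C2 bond of 5 (the carbon carrying CH2CO2Me). This gives acyclic allenyl ketone 4, which is the 1,3-hydrogen-shift isomer of conjugated ynone 3; 3 is an isomer of 5 with all 22 chain carbons, the ketone oxygen and the ester already in place.
- Disconnection B (C–C): the acyl–alkynyl bond of 3 leads back to 1 and 2.
- Ring order: the furan is the only ring and is closed in the final step by C–O bond formation.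

Assumption: the target has no stereocentre and no stereogenic double bond, so it is achiral and no stereocontrol is needed; 1 and 2 are taken as catalogue compounds.

**Route**

Step 1
Reactants: 1 heptadecanoyl chloride (1.3 equiv); 2 methyl pent-4-ynoate
Product: 3 methyl 6-oxodocos-4-ynoate
Conditions: PdCl2(PPh3)2 (2 mol%), CuI (4 mol%), Et3N (1.05 equiv), THF, 0 °C to rt, N2
Reagents that add atoms: none
Why: Acyl Sonogashira coupling: zerovalent palladium formed in situ inserts into the C–Cl bond of 1, the copper acetylide of 2 transmetalates and reductive elimination forms the acyl–alkynyl C–C bond; about one equivalent of amine at low temperature limits ketene formation from the enolisable acid chloride, the methyl ester is inert, and no stereocentre is formed.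

Step 2
Reactants: 3 methyl 6-oxodocos-4-ynoate
Product: 5 methyl 2-(5-hexadecylfuran-2-yl)acetate, via allenyl ketone 4 (not isolated)
Conditions: [{Au(IPr)}2(μ-OH)][BF4] (1.5 mol%), toluene, 60 °C, N2 (IPr = 1,3-bis(2,6-diisopropylphenyl)imidazol-2-ylidene)
Reagents that add atoms: none
Why: Proposed new method: amine-free acid–base gold cycloisomerisation of a conjugated alk-2-yn-1-one with one complex. The hydroxide-bridged digold salt dissociates into the π-acid [Au(IPr)]+ and the Brønsted base [Au(IPr)(OH)]. The base removes the γ-proton (C3–H) of the gold-bound ynone to give an α-aurated allenone, which the water just formed protonates to allenyl ketone 4. [Au(IPr)]+ then activates the C3=C4 bond of 4, and the ketone oxygen closes 5-endo onto C3, forming the new O–C bond and the ring. Loss of the C3 proton and protodeauration give the aromatic furan and return both gold species. With no free amine in solution, the competing shift of 4 to the conjugated 2,4-dienone should be slow and the ester is untouched. Closest known reaction types: CuI/Et3N cycloisomerisation of alkynyl ketones through allenyl ketones, cyclisation of allenyl ketones to furans at monovalent gold, and propargylic deprotonation at monovalent gold by ligand-borne amines. No stereocentre is formed; the allene axis of 4 vanishes on aromatisation.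

**Compound list**
1 | heptadecanoyl chloride | CCCCCCCCCCCCCCCCC(=O)Cl | starting material
2 | methyl pent-4-ynoate | C#CCCC(=O)OC | starting material
3 | methyl 6-oxodocos-4-ynoate | CCCCCCCCCCCCCCCCC(=O)C#CCCC(=O)OC | intermediate
4 | methyl 6-oxodocosa-3,4-dienoate (allenyl ketone, racemic axis, not isolated) | CCCCCCCCCCCCCCCCC(=O)C=C=CCC(=O)OC | intermediate
5 | methyl 2-(5-hexadecylfuran-2-yl)acetate (achiral) | CCCCCCCCCCCCCCCCc1ccc(CC(=O)OC)o1 | target

**Totals**
Total step count: 2. Longest linear sequence: 2 steps (1 or 2 → 3 → 5).

**Steps most likely to fail**
The route has only two steps, so both are ranked; there is no third step.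

1. Step 2 (the proposed new gold acid–base cycloisomerisation). Likely failure modes: the gold hydroxide may not remove the γ-proton fast enough, so 3 is recovered, or 4 may drift to the conjugated dienone methyl 6-oxodocosa-2,4-dienoate. The fallback uses known chemistry and closes the ring by Paal–Knorr cyclodehydration of a 1,4-diketone instead of by alkyne isomerisation. It sets out from 1 and comes back at 5.
   - 1 is acylated with the zinc homoenolate IZnCH2CH2CO2Et (from ethyl 3-iodopropanoate and zinc dust) under Pd(PPh3)4 catalysis in THF to give ethyl 4-oxoicosanoate F1.
   - LiOH in THF/water, then acid, gives 4-oxoicosanoic acid F2.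
   - 1,1'-Carbonyldiimidazole in THF converts F2 into the acyl imidazolide 1-(1H-imidazol-1-yl)icosane-1,4-dione F3, used in the flask.
   - Potassium methyl malonate (MeO2CCH2CO2K), MgCl2 and Et3N acylate the malonate to 2-(methoxycarbonyl)-3,6-dioxodocosanoic acid F4 (magnesium chelate, in the flask).
   - Acidic work-up decarboxylates F4 to methyl 3,6-dioxodocosanoate F5.
   - Catalytic TsOH in refluxing toluene with removal of water cyclises F5 to 5.

2. Step 1 (acyl Sonogashira coupling). Likely failure mode: ketene formation and self-condensation of the long-chain acid chloride with the amine, giving a low yield of 3. The fallback replaces the cross-coupling by carbonyl addition and oxidation. It sets out from 2 and comes back at 3.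
   - The zinc acetylide of 2, generated with Zn(OTf)2 and Et3N in toluene at rt (ester tolerated), adds to slowly introduced heptadecanal to give racemic methyl 6-hydroxydocos-4-ynoate F6.
   - Oxidation of the propargylic alcohol with activated MnO2 in CH2Cl2 (or Dess–Martin periodinane) gives 3.

**Further compounds**
F1 | step 2 | ethyl 4-oxoicosanoate | CCCCCCCCCCCCCCCCC(=O)CCC(=O)OCC
F2 | step 2 | 4-oxoicosanoic acid | CCCCCCCCCCCCCCCCC(=O)CCC(=O)O
F3 | step 2 | 1-(1H-imidazol-1-yl)icosane-1,4-dione | CCCCCCCCCCCCCCCCC(=O)CCC(=O)n1ccnc1
F4 | step 2 | 2-(methoxycarbonyl)-3,6-dioxodocosanoic acid | CCCCCCCCCCCCCCCCC(=O)CCC(=O)C(C(=O)O)C(=O)OC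
F5 | step 2 | methyl 3,6-dioxodocosanoate | CCCCCCCCCCCCCCCCC(=O)CCC(=O)CC(=O)OC
F6 | step 1 | methyl 6-hydroxydocos-4-ynoate (racemic) | CCCCCCCCCCCCCCCCC(O)C#CCCC(=O)OC
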